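Locants: chroman numbering for the heterocycle (O1, C2, C3, C4, C4a, C5 to C8, C8a) and primed locants for the norbornane (C1′ bridgehead on C2′ = C2, C3′ = CMe2, C4′ bridgehead, C5′–C6′ ethano bridge, C7′ methano bridge).

## Analysis of the target

- Target 21 is a spiro chroman. Ring A is a fully substituted phloroglucinol (C5–OH, C6–CHO, C7–OH, C8–CHO, O1 on C8a), ring B carries an isobutyl group at C4, and C2 is also C2′ of a 3′,3′-dimethylnorbornane.
- There are four stereocentres: 2R, 4S, 1′R and 4′S. The bridgeheads fix each other. At C2 the ether oxygen lies on the endo face of the bicycle and the C3 methylene on the exo face.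
- C4 is a 1,3-partner of C2 across ring B but has no rigid link to the bicycle before ring B exists, so it has to be set by a reagent.
- Sensitive groups are the two hydrogen-bonded aldehydes on an electron-rich ring, the free phenols, and the C2–O1 bond. That bond is a tertiary alkyl aryl ether between quaternary C3′ and bridgehead C1′; its ionisation would start a Wagner–Meerwein shift of the camphenilyl cation.
- The hard points are the fully substituted C2 next to CMe2, and the arene carbon C4a, which is flanked on both sides by oxygen-bearing carbons (C5 and C8a). Any aryl group on C4 is therefore di-ortho-substituted.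
- The feature the plan rests on: C1′, C6′, C5′, C4′ and C7′ form a cyclopentane. Without the C2–C3′ bond, what is left is a cyclopentane with an acyl carbon (C2) on C1′ and, cis to it on C4′, C3′ with its two methyls, that is, a cis-3-isopropenylcyclopentyl ketone. These carbons plus C3 are the ten carbons of a p-menthane monoterpene after ring cleavage and aldol re-closure.

## Retrosynthetic reasoning

**21 to 19 (C6–CHO and C8–CHO).** The aldehydes are cut first because they are the most fragile groups and because C6 and C8 are the only free, strongly activated positions of diol 19. A double electrophilic formylation needs no regiocontrol. It has to spare the C2–O1 ether.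

**19 to 18 (two O–benzyl bonds).** Benzyl ethers are chosen for the phenols because they survive base, organometallics, hydride reagents and radical conditions and leave under neutral hydrogenolysis, which cannot ionise C2–O1.

**18 to 17 (O1–C8a).** Ring B is opened at the aryl–oxygen bond, not at C2–O1, because substitution at C2 would pass through the rearranging camphenilyl cation. The forward step is a palladium-catalysed intramolecular etherification of tertiary alcohol 17. The leaving group must sit on the arene carbon that is ortho to C4a and meta to both benzyloxy groups. No electrophilic halogenation of a resorcinol diether can reach that position, so the bromine is carried from the start, from bromoarene 9.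

**17 to 16 (C2–C3′, the key disconnection).** Cutting this bond removes the bicycle and the quaternary carbinol centre together and leaves ketone 16, a cis-3-isopropenylcyclopentyl ketone. Forward, a hydrogen atom is delivered to the isopropenyl group and the tertiary radical closes onto the carbonyl carbon. The step must form the strained ring faster than the radical is simply reduced, and must place the side chain exo and the oxygen endo.

**16 to 13 and 14 (C4–isobutyl).** C4 is set by enantioselective conjugate addition. The isobutyl group is the nucleophile (Grignard reagent 14) and the arene sits on enone 13. The reverse polarity would need a di-ortho-substituted aryl nucleophile, which is poorly suited to catalytic asymmetric conjugate arylation. The ring α-centre C1′ is epimerisable and is adjusted to cis by base after this step.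

**13 to 8 and 11 (C3–C4).** The enone is cut at its double bond into methyl ketone 8 and the non-enolisable aldehyde 11. This is a cross-condensation with only one possible outcome.

**11 to 9 (formyl carbon).** Formylation of 9 places the future C4 next to bromine, at a position para to one ether and ortho to the other. This gives exactly the 2,4,6-pattern that ring A needs.

**8 to 6 to 4 to 2 to 1.** Ketone 8 is the conjugate-reduction product of acetylcyclopentene 6. Enone 6 is the base aldol product of keto aldehyde 4, which comes from oxidative cleavage of the ring alkene of (R)-limonene 1 via its epoxide 2. The stereocentre of 1 becomes C4′ and fixes the absolute configuration of the bicycle.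

## Alternatives that were turned down

**Alternative 1:** ring A is disconnected into dimethyl 3-oxopentanedioate A2 and the cyclic O,S-ketene acetal A3, a spiro dihydropyran that already carries C2, C4 and an ester on C4a.
- Forward: the enolate of A2 replaces the methylthio group at C8a, its second methylene then closes onto the ester (C5–C6), and enolisation gives the aromatic diester A1.
- For it: all six arene carbons and both carbon substituents arrive with the correct regiochemistry in one operation. No hindered aryl–C4 bond and no Lewis-acid formylation are needed. On ring A this is stronger than the chosen route.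
- Against it: A3 already contains the spiro centre and C4, so the two hardest problems are only moved into its preparation. The two esters of A1 must still be taken to aldehydes on a free phloroglucinol, which costs several redox and protection steps.
- Comparison: the chosen route is weaker on ring A but makes the bicycle and C2 in one step from a cheap chiral-pool ketone and is shorter overall.

**Alternative 2:** ring A is disconnected by a Diels–Alder reaction between diene A5 and the sulfinyl dihydropyranone A6.
- Forward: A5 adds across C4a=C8a, and sulfoxide elimination plus loss of the alkoxy group aromatise the adduct to chromanone A4.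
- For it: the 5,7-oxygenation is secured by the diene, and aromatisation drives the reaction. On arene regiochemistry it is at least as good as the chosen route.
- Against it: A6 must first be built with the spiro centre in place. A4 lacks the isobutyl group, so C4 has to be set late on a ketone by addition and deoxygenation or by olefination and reduction, relying on control by the spiro centre and passing through benzylic cations close to the labile C2–O1 bond. Diformylation is still required.
- Comparison: the chosen route sets C4 by catalyst control before the bicycle exists and needs fewer steps after ring formation.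

**Alternative 3:** ring B is disconnected at C2–C3 and O1–C8a into (1R,4S)-camphenilone A8 and fluoroacetophenone A9.
- Forward: the enolate of A9 adds to the exo face of A8, and the endo alkoxide displaces the ortho fluorine to give chromanone A7.
- For it: it is the most convergent route to the spiro core. Exo attack on A8 is a reliable way to place the oxygen endo, so on the certainty of the C2 configuration and on precedent for each bond type it is stronger than the chosen key step.
- Against it: the aldol addition to a ketone flanked by a quaternary carbon is reversible and crowded. The substitution at an arene carrying two donor ethers is activated only by the acyl group. C4 must again be set late on A7. A8 is not available as cheaply in high enantiomeric purity as 1.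
- Comparison: the chosen route has a riskier ring-forming step but takes absolute configuration from 1, sets C4 early and avoids late chemistry at C4.

Key step: step 8

## Remarks on the chemistry

- Remark 1: a 3,5-dioxygenated aryl group on C4 would lead to a 6,8-dioxygenated chroman. The target needs oxygen on both carbons next to C4a, so the arene in 16 and 17 is 2,4-bis(benzyloxy)-6-bromophenyl, with bromine at the future C8a.
- Remark 2: in step 7 the ligand antipode is the one that delivers isobutyl to the Si face of the β-carbon (S at the benzylic centre). This is assumed to be the (R,SP) antipode; the (S,RP) antipode is used if the sense is reversed.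

## Route

Step 1
Reactants: 1 (R)-limonene
Product: 2 (4R)-limonene 1,2-oxide (cis/trans epoxide mixture)
Conditions: mCPBA (1.05 equiv), NaHCO3, CH2Cl2, 0 °C
Reagents that add atoms: 3-chloroperoxybenzoic acid, OOC(=O)c1cccc(Cl)c1
Why: Prilezhaev epoxidation; the trisubstituted ring alkene is more electron-rich than the isopropenyl group and reacts first with one equivalent of peracid. Both epoxide diastereomers are used because C1 and C2 become carbonyl carbons in step 2, and the stereocentre is untouched.

Step 2
Reactants: 2 (4R)-limonene 1,2-oxide
Product: 4 (3R)-6-oxo-3-(prop-1-en-2-yl)heptanal, via trans-diol 3 (not isolated)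
Conditions: H5IO6 (1.2 equiv), THF–H2O, 0 °C to rt
Reagents that add atoms: water, O
Why: Acid-promoted opening of the epoxide to the diol, then Malaprade glycol cleavage in the same flask. The isopropenyl group is inert to periodate and the stereocentre is β to the aldehyde, so it cannot epimerise.

Step 3
Reactants: 4 (3R)-6-oxo-3-(prop-1-en-2-yl)heptanal
Product: 6 1-[(4S)-4-(prop-1-en-2-yl)cyclopent-1-en-1-yl]ethan-1-one, via hydroxy ketone 5 (not isolated)
Conditions: KOH (aq., dilute), THF, rt
Reagents that add atoms: none
Why: Intramolecular aldol condensation; the internal ketone enolate closes 5-exo onto the aldehyde and E1cB dehydration follows. Under hydroxide the aldol steps are reversible and the conjugated acetylcyclopentene is the thermodynamic outlet. The isopropenyl-bearing centre is not α to a carbonyl and keeps its configuration (the descriptor changes only through the priority rules).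

Step 4
Reactants: 6 1-[(4S)-4-(prop-1-en-2-yl)cyclopent-1-en-1-yl]ethan-1-one
Product: 8 1-[(3S)-3-(prop-1-en-2-yl)cyclopentyl]ethan-1-one (ring-C1 epimers; cis expected major), via silyl enol ether 7 (not isolated)
Conditions: [(Ph3P)CuH]6 (3 mol %), PhMe2SiH (1.2 equiv), toluene, rt; then K2CO3, MeOH, rt
Reagents that add atoms: none
Why: Copper hydride conjugate reduction; hydride adds to the ring β-carbon, the isolated isopropenyl alkene is not touched, and silylation of the copper enolate turns the catalyst over. Carbonate in methanol cleaves the silyl enol ether and equilibrates the new α-centre; the cis-1,3 isomer is expected to be modestly favoured, and the mixture is carried on because it is equilibrated again after step 7.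

Step 5
Reactants: 9 1,3-bis(benzyloxy)-5-bromobenzene
Product: 11 2,4-bis(benzyloxy)-6-bromobenzaldehyde, via iminium salt 10 (not isolated)
Conditions: POCl3 (1.5 equiv), DMF, 0 to 80 °C; aq. NaOAc
Reagents that add atoms: N,N-dimethylformamide, CN(C)C=O; water, O
Why: Vilsmeier–Haack formylation; the chloroiminium ion attacks the position next to bromine, which is para to one benzyloxy group and ortho to the other, while the site between the two ethers is doubly flanked and should be minor. Hydrolysis of the iminium salt gives the aldehyde with bromine already at the future C8a.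

Step 6
Reactants: 8 1-[(3S)-3-(prop-1-en-2-yl)cyclopentyl]ethan-1-one; 11 2,4-bis(benzyloxy)-6-bromobenzaldehyde
Product: 13 (2E)-3-[2,4-bis(benzyloxy)-6-bromophenyl]-1-[(3S)-3-(prop-1-en-2-yl)cyclopentyl]prop-2-en-1-one (ring-C1 epimers), via aldol adduct 12 (not isolated)
Conditions: NaOH (aq.), EtOH, rt to 40 °C
Reagents that add atoms: none
Why: Claisen–Schmidt condensation; 11 cannot enolise and only the methyl group of 8 can reach a conjugated enone by E1cB dehydration, so the cross-condensation has one outcome. The E alkene is the thermodynamic product.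

Step 7
Reactants: 13 (2E)-3-[2,4-bis(benzyloxy)-6-bromophenyl]-1-[(3S)-3-(prop-1-en-2-yl)cyclopentyl]prop-2-en-1-one; 14 isobutylmagnesium bromide
Product: 16 (3S)-3-[2,4-bis(benzyloxy)-6-bromophenyl]-5-methyl-1-[(1R,3S)-3-(prop-1-en-2-yl)cyclopentyl]hexan-1-one, via ring-C1 epimer mixture 15 (not isolated)
Conditions: CuBr·SMe2 (5 mol %), (R)-1-[(SP)-2-(diphenylphosphino)ferrocenyl]ethyldicyclohexylphosphine (6 mol %), 14 (1.3 equiv), t-BuOMe, −75 °C; aq. NH4Cl; then DBU (0.2 equiv), CH2Cl2, rt; chromatography
Reagents that add atoms: none
Why: Copper-catalysed enantioselective conjugate addition of a Grignard reagent to an acyclic β-aryl enone; the chiral diphosphine–copper complex delivers isobutyl to the Si face of the β-carbon and sets the benzylic centre as S, and the aryl bromide is inert at this temperature. DBU then equilibrates ring C1 (cis-1,3 expected to be favoured); the cis ketone is separated and the trans epimer returned to the equilibration.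

Step 8
Reactants: 16 (3S)-3-[2,4-bis(benzyloxy)-6-bromophenyl]-5-methyl-1-[(1R,3S)-3-(prop-1-en-2-yl)cyclopentyl]hexan-1-one
Product: 17 (1R,2R,4S)-2-{(2S)-2-[2,4-bis(benzyloxy)-6-bromophenyl]-4-methylpentyl}-3,3-dimethylbicyclo[2.2.1]heptan-2-ol (hydroxyl endo)
Conditions: Fe(acac)3 (1.0 equiv), PhSiH3 (2.5 equiv, slow addition), EtOH–THF (0.02 M), 60 °C, argon
Reagents that add atoms: none
Why: Proposed new method: the iron hydride formed from Fe(acac)3 and PhSiH3 gives a hydrogen atom to the terminal carbon of the isopropenyl group, the tertiary radical at C3′ attacks the carbonyl carbon C2 held within reach by the cis-1,3 arrangement, and the alkoxy radical is reduced by divalent iron to the alkoxide and protonated by ethanol; the closest known reaction type is the iron-hydride-initiated reductive cyclisation of alkene-tethered ketones to fused tertiary alcohols, which has not been shown for a bridged ring. The closure is 5-exo-trig onto the carbonyl carbon (counted through C7′) and at the same time completes the six-membered ring through C5′–C6′, which is the bicyclo[2.2.1]heptane. C4′ comes unchanged from 1, and C1′ is locked as R because only the cis epimer can bridge. The new centre C2 is set by the rotamer of the acyl group in the transition state: the bulky 2-aryl-4-methylpentyl chain should turn to the open exo side (syn to C7′) and the oxygen to the endo side under the C5′–C6′ bridge, which gives the 2R alcohol, but this is a steric argument and is not assured. The step needs hydrogen-atom transfer only to the 1,1-disubstituted alkene, and the aryl bromide, benzyl ethers and ketone are inert to the hydride. It also needs ring closure and capture of the strained alkoxy radical to outrun both β-scission back to the tertiary radical and direct reduction of that radical to an isopropyl group. Stoichiometric iron (ketone bound to the Lewis-acidic metal, inner-sphere reduction of the oxygen radical), slow addition of silane and dilution are chosen to favour this.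

Step 9
Reactants: 17 (1R,2R,4S)-2-{(2S)-2-[2,4-bis(benzyloxy)-6-bromophenyl]-4-methylpentyl}-3,3-dimethylbicyclo[2.2.1]heptan-2-ol
Product: 18 (2R,4S,1′R,4′S)-5,7-bis(benzyloxy)-4-isobutyl-3′,3′-dimethylspiro[chromane-2,2′-norbornane]
Conditions: Pd(OAc)2 (5 mol %), 2-(di-tert-butylphosphino)-1,1′-binaphthyl (6 mol %), Cs2CO3 (1.5 equiv), toluene, 80 °C
Reagents that add atoms: none
Why: Buchwald–Hartwig-type intramolecular C–O coupling; zerovalent palladium inserts into the C8a–Br bond, the caesium alkoxide binds, and the bulky electron-rich phosphine forces C–O reductive elimination to the six-membered ether. The tertiary alkoxide has no carbinol hydrogen, so oxidation to a carbonyl cannot compete, and the C2–O bond is never broken, so the endo configuration is kept.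

Step 10
Reactants: 18 (2R,4S,1′R,4′S)-5,7-bis(benzyloxy)-4-isobutyl-3′,3′-dimethylspiro[chromane-2,2′-norbornane]
Product: 19 (2R,4S,1′R,4′S)-4-isobutyl-3′,3′-dimethylspiro[chromane-2,2′-norbornane]-5,7-diol
Conditions: H2 (1 atm), 10% Pd/C, EtOAc–MeOH, rt
Reagents that add atoms: none
Why: Hydrogenolysis of the two benzyl aryl ethers; O1–C2 is a non-benzylic tertiary alkyl aryl ether and C4–C4a is a carbon–carbon bond, so both survive.

Step 11
Reactants: 19 (2R,4S,1′R,4′S)-4-isobutyl-3′,3′-dimethylspiro[chromane-2,2′-norbornane]-5,7-diol
Product: 21 (2R,4S,1′R,4′S)-5,7-dihydroxy-4-isobutyl-3′,3′-dimethylspiro[chromane-2,2′-norbornane]-6,8-dicarbaldehyde (CNP0150011.1), via bis(chloromethoxymethyl) arene 20 (not isolated)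
Conditions: Cl2CHOMe (4 equiv), TiCl4 (5 equiv), CH2Cl2, −20 to 0 °C; ice–1 M HCl
Reagents that add atoms: dichloromethyl methyl ether, COC(Cl)Cl; water, O
Why: Rieche formylation; the titanium phenoxide directs the electrophile to C6 and C8, the only free positions, each ortho or para to three oxygens, and hydrolysis of the α-chloro ethers on work-up gives the dialdehyde. The strong activation and excess reagent should allow the second formylation despite the first formyl group.

## Compound list

1 | (R)-(+)-limonene, (4R)-1-methyl-4-(prop-1-en-2-yl)cyclohex-1-ene | CC1=CC[C@@H](CC1)C(C)=C | starting material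
2 | (4R)-limonene 1,2-oxide, cis/trans epoxide mixture | CC12CC[C@H](CC1O2)C(C)=C | intermediate
3 | (4R)-1-methyl-4-(prop-1-en-2-yl)cyclohexane-1,2-diol (trans-diol, not isolated) | CC1(O)CC[C@H](CC1O)C(C)=C | intermediate
4 | (3R)-6-oxo-3-(prop-1-en-2-yl)heptanal | CC(=O)CC[C@H](CC=O)C(C)=C | intermediate
5 | 1-[(4R)-2-hydroxy-4-(prop-1-en-2-yl)cyclopentyl]ethan-1-one (diastereomer mixture, not isolated) | CC(=O)C1C(O)C[C@@H](C1)C(C)=C | intermediate
6 | 1-[(4S)-4-(prop-1-en-2-yl)cyclopent-1-en-1-yl]ethan-1-one | CC(=O)C1=CC[C@@H](C1)C(C)=C | intermediate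
7 | dimethyl(phenyl){1-[(3S)-3-(prop-1-en-2-yl)cyclopentylidene]ethoxy}silane (not isolated) | CC(O[Si](C)(C)c1ccccc1)=C1CC[C@@H](C1)C(C)=C | intermediate
8 | 1-[(3S)-3-(prop-1-en-2-yl)cyclopentyl]ethan-1-one, ring-C1 epimers, cis (1R,3S) expected major | CC(=O)C1CC[C@@H](C1)C(C)=C | intermediate
9 | 1,3-bis(benzyloxy)-5-bromobenzene | Brc1cc(OCc2ccccc2)cc(OCc2ccccc2)c1 | starting material
10 | N-{[2,4-bis(benzyloxy)-6-bromophenyl]methylidene}-N-methylmethanaminium dichlorophosphate (not isolated) | C[N+](C)=Cc1c(Br)cc(OCc2ccccc2)cc1OCc1ccccc1.[O-]P(=O)(Cl)Cl | intermediate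
11 | 2,4-bis(benzyloxy)-6-bromobenzaldehyde | O=Cc1c(Br)cc(OCc2ccccc2)cc1OCc1ccccc1 | intermediate
12 | 3-[2,4-bis(benzyloxy)-6-bromophenyl]-3-hydroxy-1-[(3S)-3-(prop-1-en-2-yl)cyclopentyl]propan-1-one (diastereomer mixture, not isolated) | OC(CC(=O)C1CC[C@@H](C1)C(C)=C)c1c(Br)cc(OCc2ccccc2)cc1OCc1ccccc1 | intermediate
13 | (2E)-3-[2,4-bis(benzyloxy)-6-bromophenyl]-1-[(3S)-3-(prop-1-en-2-yl)cyclopentyl]prop-2-en-1-one, ring-C1 epimers | O=C(/C=C/c1c(Br)cc(OCc2ccccc2)cc1OCc1ccccc1)C1CC[C@@H](C1)C(C)=C | intermediate
14 | isobutylmagnesium bromide, (2-methylpropyl)magnesium bromide | CC(C)C[Mg]Br | starting material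
15 | (3S)-3-[2,4-bis(benzyloxy)-6-bromophenyl]-5-methyl-1-[(3S)-3-(prop-1-en-2-yl)cyclopentyl]hexan-1-one, ring-C1 epimers (not isolated) | CC(C)C[C@H](c1c(OCc2ccccc2)cc(OCc2ccccc2)cc1Br)CC(=O)C1CC[C@@H](C1)C(C)=C | intermediate
16 | (3S)-3-[2,4-bis(benzyloxy)-6-bromophenyl]-5-methyl-1-[(1R,3S)-3-(prop-1-en-2-yl)cyclopentyl]hexan-1-one (cis) | CC(C)C[C@H](c1c(OCc2ccccc2)cc(OCc2ccccc2)cc1Br)CC(=O)[C@@H]1CC[C@@H](C1)C(C)=C | intermediate
17 | (1R,2R,4S)-2-{(2S)-2-[2,4-bis(benzyloxy)-6-bromophenyl]-4-methylpentyl}-3,3-dimethylbicyclo[2.2.1]heptan-2-ol, hydroxyl endo | CC(C)C[C@H](c1c(OCc2ccccc2)cc(OCc2ccccc2)cc1Br)C[C@@]2(O)[C@@H]1CC[C@@H](C1)C2(C)C | intermediate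
18 | (2R,4S,1′R,4′S)-5,7-bis(benzyloxy)-4-isobutyl-3′,3′-dimethylspiro[chromane-2,2′-norbornane] | CC(C)C[C@H]1C[C@@]2(Oc3cc(OCc4ccccc4)cc(OCc4ccccc4)c31)[C@@H]1CC[C@@H](C1)C2(C)C | intermediate
19 | (2R,4S,1′R,4′S)-4-isobutyl-3′,3′-dimethylspiro[chromane-2,2′-norbornane]-5,7-diol | CC(C)C[C@H]1C[C@@]2(Oc3cc(O)cc(O)c31)[C@@H]1CC[C@@H](C1)C2(C)C | intermediate
20 | (2R,4S,1′R,4′S)-6,8-bis[chloro(methoxy)methyl]-4-isobutyl-3′,3′-dimethylspiro[chromane-2,2′-norbornane]-5,7-diol (as titanium phenoxide, not isolated) | CC(C)C[C@H]1C[C@@]2(Oc3c(C(Cl)OC)c(O)c(C(Cl)OC)c(O)c31)[C@@H]1CC[C@@H](C1)C2(C)C | intermediate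
21 | (2R,4S,1′R,4′S)-5,7-dihydroxy-4-isobutyl-3′,3′-dimethylspiro[chromane-2,2′-norbornane]-6,8-dicarbaldehyde | CC(C)C[C@H]1C[C@@]2(Oc3c(C=O)c(O)c(C=O)c(O)c31)[C@@H]1CC[C@@H](C1)C2(C)C | target

## Step count and least certain steps

Total step count: 11. Longest linear sequence: 10 steps (steps 1 to 4 and 6 to 11, from 1 to 21); step 5 is a one-step branch.

**Step 8 (key step).**
- What may go wrong: ring closure may fail to compete. The strained norbornyloxy radical can revert by β-scission to the tertiary radical, which is then reduced, so the isopropenyl group is merely hydrogenated. Rotamer control at C2 may be incomplete and give poor exo/endo selectivity. Any trans epimer left in 16 is lost to alkene reduction.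
- Fallback (known chemistry; makes C2–C3 instead of C2–C3′): it sets out from aldehyde 11 and Grignard reagent 14 and returns at 17. Horner–Wadsworth–Emmons reaction of 11 with trimethyl phosphonoacetate gives methyl (2E)-3-[2,4-bis(benzyloxy)-6-bromophenyl]prop-2-enoate F1. Copper-catalysed enantioselective addition of 14 (CuI, Tol-BINAP antipode chosen for 3S, t-BuOMe, −40 °C) gives methyl (3S)-3-[2,4-bis(benzyloxy)-6-bromophenyl]-5-methylhexanoate F2. Saponification with LiOH gives (3S)-3-[2,4-bis(benzyloxy)-6-bromophenyl]-5-methylhexanoic acid F3. Barton decarboxylative iodination (thiohydroxamate ester, CHI3, light) gives (2R)-2-[2,4-bis(benzyloxy)-6-bromophenyl]-1-iodo-4-methylpentane F4. Magnesium insertion into the alkyl iodide at low temperature and transmetalation with CeCl3 give an organocerium reagent that adds to the exo face of (1R,4S)-camphenilone F5, which gives 17 with the hydroxyl endo.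

**Step 7.**
- What may go wrong: poor facial selectivity, because the di-ortho-substituted aryl group is twisted out of the enone plane and screens both faces. Slow 1,4-addition to the electron-rich enone may also let 1,2-addition compete.
- Fallback (stereocontrol by separation instead of by catalyst): it sets out from 13 and returns at 18. Addition of the Gilman-type cuprate made from 14 and CuI (with Me3SiCl, THF, −78 °C), followed by the DBU equilibration, gives 16 together with its benzylic epimer (3R)-3-[2,4-bis(benzyloxy)-6-bromophenyl]-5-methyl-1-[(1R,3S)-3-(prop-1-en-2-yl)cyclopentyl]hexan-1-one F6. The pair is taken through steps 8 and 9, in which F6 gives (1R,2R,4S)-2-{(2R)-2-[2,4-bis(benzyloxy)-6-bromophenyl]-4-methylpentyl}-3,3-dimethylbicyclo[2.2.1]heptan-2-ol F7 and then (2R,4R,1′R,4′S)-5,7-bis(benzyloxy)-4-isobutyl-3′,3′-dimethylspiro[chromane-2,2′-norbornane] F8. Chromans 18 and F8 differ in the cis/trans relation of the substituents at C2 and C4 on ring B and are separated by chromatography.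

**Step 9.**
- What may go wrong: slow reductive elimination of the very hindered tertiary alkoxide from palladium, which leads to hydrodebromination of the arene or to β-carbon elimination that opens the norbornanol.
- Fallback (copper-mediated closure via the iodide): it sets out from 17 and returns at 18. Aromatic Finkelstein exchange (CuI cat., NaI, trans-N,N′-dimethylcyclohexane-1,2-diamine, dioxane, 110 °C) gives (1R,2R,4S)-2-{(2S)-2-[2,4-bis(benzyloxy)-6-iodophenyl]-4-methylpentyl}-3,3-dimethylbicyclo[2.2.1]heptan-2-ol F9. Ullmann-type etherification (CuI, 3,4,7,8-tetramethyl-1,10-phenanthroline, Cs2CO3, toluene, 110 °C) then closes ring B to 18.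

**Step 11.**
- What may go wrong: TiCl4 may ionise the C2–O1 bond, which is followed by Wagner–Meerwein rearrangement or ring opening. The second formylation may also stall after the first formyl group has deactivated the ring.
- Fallback (base-mediated, no strong Lewis acid): it sets out from 19 and returns at 21. Magnesium-mediated ortho-formylation (MgCl2, Et3N, excess paraformaldehyde, MeCN, reflux) formylates through the magnesium phenoxide by hydroxymethylation and hydride transfer to formaldehyde. No new isolated compound is made.

## Further compounds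

F1 | step 8 | methyl (2E)-3-[2,4-bis(benzyloxy)-6-bromophenyl]prop-2-enoate | COC(=O)/C=C/c1c(Br)cc(OCc2ccccc2)cc1OCc1ccccc1
F2 | step 8 | methyl (3S)-3-[2,4-bis(benzyloxy)-6-bromophenyl]-5-methylhexanoate | CC(C)C[C@H](c1c(OCc2ccccc2)cc(OCc2ccccc2)cc1Br)CC(=O)OC
F3 | step 8 | (3S)-3-[2,4-bis(benzyloxy)-6-bromophenyl]-5-methylhexanoic acid | CC(C)C[C@H](c1c(OCc2ccccc2)cc(OCc2ccccc2)cc1Br)CC(=O)O
F4 | step 8 | (2R)-2-[2,4-bis(benzyloxy)-6-bromophenyl]-1-iodo-4-methylpentane | CC(C)C[C@H](c1c(OCc2ccccc2)cc(OCc2ccccc2)cc1Br)CI
F5 | step 8 | (1R,4S)-camphenilone, (1R,4S)-3,3-dimethylbicyclo[2.2.1]heptan-2-one | O=C1[C@@H]2CC[C@@H](C2)C1(C)C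
F6 | step 7 | (3R)-3-[2,4-bis(benzyloxy)-6-bromophenyl]-5-methyl-1-[(1R,3S)-3-(prop-1-en-2-yl)cyclopentyl]hexan-1-one | CC(C)C[C@@H](c1c(OCc2ccccc2)cc(OCc2ccccc2)cc1Br)CC(=O)[C@@H]1CC[C@@H](C1)C(C)=C
F7 | step 7 | (1R,2R,4S)-2-{(2R)-2-[2,4-bis(benzyloxy)-6-bromophenyl]-4-methylpentyl}-3,3-dimethylbicyclo[2.2.1]heptan-2-ol | CC(C)C[C@@H](c1c(OCc2ccccc2)cc(OCc2ccccc2)cc1Br)C[C@@]2(O)[C@@H]1CC[C@@H](C1)C2(C)C
F8 | step 7 | (2R,4R,1′R,4′S)-5,7-bis(benzyloxy)-4-isobutyl-3′,3′-dimethylspiro[chromane-2,2′-norbornane] | CC(C)C[C@@H]1C[C@@]2(Oc3cc(OCc4ccccc4)cc(OCc4ccccc4)c31)[C@@H]1CC[C@@H](C1)C2(C)C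
F9 | step 9 | (1R,2R,4S)-2-{(2S)-2-[2,4-bis(benzyloxy)-6-iodophenyl]-4-methylpentyl}-3,3-dimethylbicyclo[2.2.1]heptan-2-ol | CC(C)C[C@H](c1c(OCc2ccccc2)cc(OCc2ccccc2)cc1I)C[C@@]2(O)[C@@H]1CC[C@@H](C1)C2(C)C
F0 | step 11 | none | none
A1 | alternative 1 | dimethyl (2R,4S,1′R,4′S)-5,7-dihydroxy-4-isobutyl-3′,3′-dimethylspiro[chromane-2,2′-norbornane]-6,8-dicarboxylate | CC(C)C[C@H]1C[C@@]2(Oc3c(C(=O)OC)c(O)c(C(=O)OC)c(O)c31)[C@@H]1CC[C@@H](C1)C2(C)C
A2 | alternative 1 | dimethyl 3-oxopentanedioate | COC(=O)CC(=O)CC(=O)OC
A3 | alternative 1 | methyl (2R,4S,1′R,4′S)-4-isobutyl-3′,3′-dimethyl-6-(methylsulfanyl)-3,4-dihydrospiro[pyran-2,2′-norbornane]-5-carboxylate | CC(C)C[C@H]1C[C@@]2(OC(SC)=C1C(=O)OC)[C@@H]1CC[C@@H](C1)C2(C)C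
A4 | alternative 2 | (2R,1′R,4′S)-5,7-dihydroxy-3′,3′-dimethylspiro[chromane-2,2′-norbornan]-4-one | O=C1C[C@@]2(Oc3cc(O)cc(O)c31)[C@@H]1CC[C@@H](C1)C2(C)C
A5 | alternative 2 | 1-methoxy-1,3-bis(trimethylsilyloxy)buta-1,3-diene | COC(O[Si](C)(C)C)=CC(=C)O[Si](C)(C)C
A6 | alternative 2 | (2R,1′R,4′S)-3′,3′-dimethyl-5-(phenylsulfinyl)-2,3-dihydrospiro[pyran-2,2′-norbornan]-4-one | O=C1C[C@@]2(OC=C1S(=O)c1ccccc1)[C@@H]1CC[C@@H](C1)C2(C)C
A7 | alternative 3 | (2R,1′R,4′S)-5,7-bis(benzyloxy)-3′,3′-dimethylspiro[chromane-2,2′-norbornan]-4-one | O=C1C[C@@]2(Oc3cc(OCc4ccccc4)cc(OCc4ccccc4)c31)[C@@H]1CC[C@@H](C1)C2(C)C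
A8 | alternative 3 | (1R,4S)-camphenilone, (1R,4S)-3,3-dimethylbicyclo[2.2.1]heptan-2-one | O=C1[C@@H]2CC[C@@H](C2)C1(C)C
A9 | alternative 3 | 1-[2,4-bis(benzyloxy)-6-fluorophenyl]ethan-1-one | CC(=O)c1c(F)cc(OCc2ccccc2)cc1OCc1ccccc1
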